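The acrylic acid unit (C15 acid, C16=C17) hangs on C13 of carbocycle A (C8, C9, C11, C12, C13, C14), 1,4-trans to the spiro carbon C10. Cutting C12–C13 leads back to a C12 radical, made from a vinyl group on C9, and a C14-linked (Z)-2-(phenylsulfonylmethyl)enoate whose sulfonyl group leaves as C16=C17 forms.
Precursor 21 comes from the spiro alkylidene-malonate lactone 12 by vinyl-copper addition at C9, then C8 alkylation with bromo allyl sulfone 20 (methyl acrylate + silyloxyacetaldehyde + PhSO2Na).
Lactone 12 comes from an intramolecular Knoevenagel condensation (C8 malonate on O–C20, C9 aldehyde) on a 6-oxabicyclo[3.2.1]octan-3-one. C10 is quaternised at the enone stage (C9 first, C20 second), and C5 comes from an enantioselective vinyl addition to 4,4-dimethylcyclohexadienone.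
Ring order: cyclohexanone (present in 1) → tetrahydrofuran bridge C3–O–C6 → spiro δ-lactone → ring A. The C8 ester is then removed and the acrylate ester cleaved.
Key step: step 15

Numbering:
- Cyclohexanone ring: C1 (C=O), C2, C3 (O-bearing), C4 (CMe2), C5, C10 (spiro).
- Bridge: C3–O–C6–C5.
- Lactone: C10, C9, C8, C7 (C=O), O, C20.
- Ring A: C8, C9, C11, C12, C13, C14.
- Acrylic acid: C16 (α), C17 (=CH2), C15 (CO2H).

Assumption: the facial sense of the rhodium/(S)-BINAP addition in step 1 is taken to be that known for cyclohex-2-enone. If the gem-dimethyl group reverses it, (R)-BINAP is used.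

Design points:
- (a) A ketone that still carries H on C10 next to an alkylidene malonate closes through its enol oxygen to a 2-pyranone, so C10 is made quaternary before C8=C9 exists.
- (b) A free C6 hydroxyl would add to C9 of the alkylidene malonate, so the C3–O–C6 bridge is closed first.
- (c) The C1 ketone calls for rhodium-catalysed hydroboration.
- (d) The slow 6-exo closure calls for a hyponitrite initiator under nitrogen, because dissolved oxygen would capture the C12 radical.

Step 1
Reactants: 1 4,4-dimethylcyclohexa-2,5-dien-1-one
Product: 2 (S)-4,4-dimethyl-5-vinylcyclohex-2-en-1-one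
Conditions: CH2=CHBF3K (0.8 equiv), [Rh(cod)2]BF4 (3 mol%), (S)-BINAP (3.3 mol%), toluene/H2O 10:1, 100 °C
Reagents that add atoms: potassium vinyltrifluoroborate, C=C[B-](F)(F)F.[K+]
Why: Rhodium-catalysed asymmetric 1,4-addition (Hayashi–Miyaura reaction), in which the two enone arms of 1 are homotopic, the (S)-BINAP–rhodium vinyl species picks one face as it does with cyclohex-2-enone and so sets C5, and a deficit of the boron reagent holds back a second addition.

Step 2
Reactants: 2 (S)-4,4-dimethyl-5-vinylcyclohex-2-en-1-one
Product: 3 trans-6-(benzyloxymethyl)-4,4-dimethyl-5-vinylcyclohex-2-en-1-one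
Conditions: LDA, THF, −78 °C; BnOCH2Cl, −78 → −30 °C
Reagents that add atoms: benzyl chloromethyl ether, ClCOCc1ccccc1
Why: Kinetic enolate alkylation, in which C10 is the only enolisable carbon of 2 (C2 is vinylic, C4 quaternary), the single cross-conjugated enolate is alkylated at carbon anti to the vinyl group, and the C10 configuration does not matter because step 3 flattens this centre again.

Step 3
Reactants: 3 trans-6-(benzyloxymethyl)-4,4-dimethyl-5-vinylcyclohex-2-en-1-one
Product: 4 6-(benzyloxymethyl)-6-(hydroxymethyl)-4,4-dimethyl-5-vinylcyclohex-2-en-1-one (C9H2OBn cis and C20H2OH trans to the vinyl group)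
Conditions: LDA, THF, −78 °C; anhydrous CH2O in THF, −78 °C; AcOH quench at −78 °C
Reagents that add atoms: formaldehyde, C=O
Why: Aldol hydroxymethylation of the tetrasubstituted lithium enolate, in which allylic strain with the C10 side chain holds the C5 vinyl group pseudo-axial, formaldehyde therefore arrives from the opposite face and sets the quaternary C10 with C20 trans and C9 cis to C6, while the low temperature and the cold acid quench hold back loss of benzyl oxide and retro-aldol cleavage.

Step 4
Reactants: 4 6-(benzyloxymethyl)-6-(hydroxymethyl)-4,4-dimethyl-5-vinylcyclohex-2-en-1-one; 5 methyl malonyl chloride (methyl 3-chloro-3-oxopropanoate)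
Product: 6 [1-(benzyloxymethyl)-5,5-dimethyl-2-oxo-6-vinylcyclohex-3-en-1-yl]methyl methyl malonate
Conditions: pyridine, CH2Cl2, 0 °C
Reagents that add atoms: none
Why: O-Acylation of the primary neopentyl alcohol by an acid chloride, which brings in C7, C8 and the activating ester, blocks retro-aldol loss of C20 and keeps this oxygen out of the later oxa-Michael step.

Step 5
Reactants: 6 [1-(benzyloxymethyl)-5,5-dimethyl-2-oxo-6-vinylcyclohex-3-en-1-yl]methyl methyl malonate
Product: 8 [1-(benzyloxymethyl)-6-(hydroxymethyl)-5,5-dimethyl-2-oxocyclohex-3-en-1-yl]methyl methyl malonate, via C6 aldehyde 7 (not isolated)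
Conditions: O3, CH2Cl2/MeOH, −78 °C (Sudan Red 7B end point); Me2S, → rt; recool, NaBH4, −78 °C
Reagents that add atoms: ozone, [O-][O+]=O
Why: Ozonolysis followed by chemoselective borohydride reduction, in which the vinyl group is far more electron-rich than the enone alkene and is cleaved first, an aldehyde is reduced at −78 °C much faster than a conjugated α-quaternary ketone, and the aldehyde is not isolated so that C5, for the moment α to a carbonyl group, has no chance to epimerise.

Step 6
Reactants: 8 [1-(benzyloxymethyl)-6-(hydroxymethyl)-5,5-dimethyl-2-oxocyclohex-3-en-1-yl]methyl methyl malonate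
Product: 9 [2-(benzyloxymethyl)-8,8-dimethyl-3-oxo-6-oxabicyclo[3.2.1]octan-2-yl]methyl methyl malonate
Conditions: camphorsulfonic acid (10 mol%), CH2Cl2, rt
Reagents that add atoms: none
Why: Acid-catalysed intramolecular oxa-Michael addition (5-exo-trig) helped by the gem-dimethyl group at C4 (Thorpe–Ingold effect), in which the one-carbon tether can reach C3 only from the face that carries C6 and so sets C3, and which removes the free C6 hydroxyl before C9 is made electrophilic.

Step 7
Reactants: 9 [2-(benzyloxymethyl)-8,8-dimethyl-3-oxo-6-oxabicyclo[3.2.1]octan-2-yl]methyl methyl malonate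
Product: 10 [2-(hydroxymethyl)-8,8-dimethyl-3-oxo-6-oxabicyclo[3.2.1]octan-2-yl]methyl methyl malonate
Conditions: H2 (1 atm), Pd/C, EtOAc, rt
Reagents that add atoms: none
Why: Hydrogenolysis of the benzyl ether, possible here because 9 holds no alkene and its ketone, esters and bridging ether are inert to hydrogen over Pd/C at 1 atm.

Step 8
Reactants: 10 [2-(hydroxymethyl)-8,8-dimethyl-3-oxo-6-oxabicyclo[3.2.1]octan-2-yl]methyl methyl malonate
Product: 12 spiro lactone methyl 8,8-dimethyl-3,6'-dioxo-2'H,6'H-spiro[6-oxabicyclo[3.2.1]octane-2,3'-pyran]-5'-carboxylate, via C9 aldehyde 11 (not isolated)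
Conditions: Dess–Martin periodinane, CH2Cl2, 0 °C → rt; then piperidine (20 mol%), rt
Reagents that add atoms: none
Why: Dess–Martin oxidation followed by intramolecular Knoevenagel condensation (piperidinium acetate forms from the acetic acid released by the oxidant), in which the malonate CH2 (C8) reaches the non-enolisable C9 aldehyde through a six-membered ring much faster than the hindered C1 ketone, loss of water gives C8=C9, and no stereocentre is touched.

Step 9
Reactants: 12 spiro alkylidene-malonate lactone
Product: 13 methyl 8,8-dimethyl-3,6'-dioxo-4'-vinyl-tetrahydrospiro[6-oxabicyclo[3.2.1]octane-2,3'-pyran]-5'-carboxylate (C9 vinyl on the lactone face that carries C1)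
Conditions: CH2=CHMgBr (1.3 equiv), CuBr·SMe2 (20 mol%), THF, −78 °C; sat. aq. NH4Cl
Reagents that add atoms: vinylmagnesium bromide, C=C[Mg]Br
Why: Copper-catalysed conjugate addition of a vinyl Grignard reagent to an alkylidene-malonate acceptor, much faster at −78 °C than attack on the α-quaternary ketone, in which the vinyl group enters anti to the pseudo-axial bulky C5 arm of the spiro centre, on the face flanked by the flat C1 carbonyl, and so sets C9, while C8 remains a labile malonate-type centre.

Step 10
Reactants: 14 methyl acrylate; 15 (tert-butyldimethylsilyloxy)acetaldehyde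
Product: 16 methyl 4-(tert-butyldimethylsilyloxy)-3-hydroxy-2-methylenebutanoate (racemic)
Conditions: DABCO (30 mol%), neat, rt
Reagents that add atoms: none
Why: Morita–Baylis–Hillman reaction, in which the ammonium enolate formed from DABCO and the acrylate attacks the aldehyde, and whose racemic carbinol centre is erased in step 12.

Step 11
Reactants: 16 methyl 4-(tert-butyldimethylsilyloxy)-3-hydroxy-2-methylenebutanoate
Product: 17 methyl 3-acetoxy-4-(tert-butyldimethylsilyloxy)-2-methylenebutanoate (racemic)
Conditions: Ac2O, pyridine, DMAP (cat.), CH2Cl2, 0 °C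
Reagents that add atoms: acetic anhydride, CC(=O)OC(C)=O
Why: Acetylation turns the allylic hydroxyl into a leaving group for the allylic substitution that follows.

Step 12
Reactants: 17 methyl 3-acetoxy-4-(tert-butyldimethylsilyloxy)-2-methylenebutanoate; 18 sodium benzenesulfinate
Product: 19 methyl (Z)-4-(tert-butyldimethylsilyloxy)-2-(phenylsulfonylmethyl)but-2-enoate
Conditions: DMF, rt
Reagents that add atoms: none
Why: SN2′ displacement of a Morita–Baylis–Hillman acetate, in which the soft sulfur of the sulfinate attacks the terminal CH2, acetate leaves, and the trisubstituted enoate forms with CH2OTBS trans to the ester (Z), the usual outcome for acrylate-derived acetates and a geometry that disappears again in step 15.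

Step 13
Reactants: 19 methyl (Z)-4-(tert-butyldimethylsilyloxy)-2-(phenylsulfonylmethyl)but-2-enoate
Product: 20 methyl (Z)-4-bromo-2-(phenylsulfonylmethyl)but-2-enoate
Conditions: Ph3PBr2, CH2Cl2, 0 °C → rt
Reagents that add atoms: dibromotriphenylphosphorane, BrP(Br)(c1ccccc1)(c1ccccc1)c1ccccc1
Why: Direct conversion of a primary allylic silyl ether into the bromide (oxyphosphonium formation, then SN2 by bromide), which leaves ester, sulfone and alkene geometry untouched.

Step 14
Reactants: 13 C9-vinyl lactone ester; 20 methyl (Z)-4-bromo-2-(phenylsulfonylmethyl)but-2-enoate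
Product: 21 spiro lactone with C9 vinyl group and at C8 a methyl ester plus the (Z)-CH2CH=C(CH2SO2Ph)CO2Me chain (chain trans to vinyl)
Conditions: NaH (1.0 equiv), THF/DMF, 0 °C; then 20, 0 °C → rt
Reagents that add atoms: none
Why: Malonate-type alkylation, in which NaH removes only the C8 proton (far more acidic than the ketone α-protons or the sulfonyl CH2 of 20), the soft enolate displaces the primary allylic bromide (SN2) from the face opposite the C9 vinyl group, and C8 is reset in step 16 so that its configuration matters only for the shape of the key transition state.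

Step 15
Reactants: 21 spiro lactone with C9 vinyl group and C8 allyl sulfone chain
Product: 23 ring-A acrylate that still carries the C8 methyl ester, via B-alkylcatecholborane 22 (not isolated)
Conditions: catecholborane (1.2 equiv), RhCl(PPh3)3 (2 mol%), THF, 0 °C → rt; t-BuOH (0.3 equiv); solvent change to benzene (0.05 M), di-tert-butyl hyponitrite (10 mol%), N2, 70 °C
Reagents that add atoms: catecholborane, B1Oc2ccccc2O1 (boron and catecholate are held only in 22; 23 keeps one hydrogen)
Why: Rhodium-catalysed anti-Markovnikov hydroboration puts boron on C12 of the only unactivated alkene and spares the C1 ketone and the enoate; tert-butoxyl radicals then release the primary C12 radical from boron by homolytic substitution, this nucleophilic radical adds to the electron-poor C13, and the C16 radical loses PhSO2• by β-scission, which creates C16=C17 and carries the chain by attacking the boron of the next molecule of 22. The closest known reaction is the tin-free radical allylation of B-alkylcatecholboranes with 2-(arylsulfonylmethyl)acrylates, joined here to the familiar cyclisation of alkyl radicals onto enoates. Ring A (C8, C9, C11, C12, C13, C14) closes in the 6-exo-trig mode by forming C12–C13. C13 is set in a chair transition state with C9–C10, C8–C7 and the acceptor alkene equatorial, because an axial acceptor would run into the axial C8 ester, and this places C16 trans to C10. The step needs ring closure to outrun hydrogen abstraction, 1,5-hydrogen transfer from allylic C14 and capture by oxygen. The polarity match between the alkyl radical and the enoate, the folding imposed by the two quaternary neighbours C8 and C10, the exclusion of air and the use of t-BuOH instead of methanol (no free catechol as hydrogen donor) work in that direction.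

Step 16
Reactants: 23 ring-A acrylate with C8 methyl ester
Product: 24 methyl ester of the target (cis-fused lactone with H8 and H9 on the same face)
Conditions: LiCl (5 equiv), H2O (5 equiv), DMSO, BHT, 140 °C
Reagents that add atoms: none
Why: Krapcho dealkoxycarbonylation, in which chloride dealkylates the ester geminal to the lactone carbonyl, CO2 is lost, and water protonates the lactone enolate from the open equatorial side of ring A (the axial side is screened by the axial hydrogens on C11 and C13), leaving C7 axial and giving the cis-fused lactone, while neopentyl C20 resists chloride and BHT guards the acrylate.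

Step 17
Reactants: 24 methyl ester of the target
Product: 25 target acid CNP0268721.1
Conditions: Me3SnOH (5 equiv), 1,2-dichloroethane, 70 °C; 1 M HCl work-up
Reagents that add atoms: trimethyltin hydroxide, C[Sn](C)(C)O
Why: Mild methyl ester cleavage with Me3SnOH (tin carboxylate, then acid), near-neutral conditions that spare C8 and the β-alkoxy ketone, and after which any lactone opened on the way closes again on acidification.

Compound list
1 | 4,4-dimethylcyclohexa-2,5-dien-1-one | CC1(C)C=CC(=O)C=C1 | starting material
2 | (S)-4,4-dimethyl-5-vinylcyclohex-2-en-1-one | C=C[C@@H]1CC(=O)C=CC1(C)C | intermediate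
3 | 6-(benzyloxymethyl)-4,4-dimethyl-5-vinylcyclohex-2-en-1-one, CH2OBn trans to vinyl | C=C[C@@H]1[C@@H](COCc2ccccc2)C(=O)C=CC1(C)C | intermediate
4 | 6-(benzyloxymethyl)-6-(hydroxymethyl)-4,4-dimethyl-5-vinylcyclohex-2-en-1-one, CH2OBn cis and CH2OH trans to vinyl | C=C[C@@H]1[C@](CO)(COCc2ccccc2)C(=O)C=CC1(C)C | intermediate
5 | methyl malonyl chloride | COC(=O)CC(=O)Cl | starting material
6 | [1-(benzyloxymethyl)-5,5-dimethyl-2-oxo-6-vinylcyclohex-3-en-1-yl]methyl methyl malonate | C=C[C@@H]1[C@](COC(=O)CC(=O)OC)(COCc2ccccc2)C(=O)C=CC1(C)C | intermediate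
7 | [1-(benzyloxymethyl)-6-formyl-5,5-dimethyl-2-oxocyclohex-3-en-1-yl]methyl methyl malonate (not isolated) | O=C[C@@H]1[C@](COC(=O)CC(=O)OC)(COCc2ccccc2)C(=O)C=CC1(C)C | intermediate
8 | [1-(benzyloxymethyl)-6-(hydroxymethyl)-5,5-dimethyl-2-oxocyclohex-3-en-1-yl]methyl methyl malonate | OC[C@@H]1[C@](COC(=O)CC(=O)OC)(COCc2ccccc2)C(=O)C=CC1(C)C | intermediate
9 | [2-(benzyloxymethyl)-8,8-dimethyl-3-oxo-6-oxabicyclo[3.2.1]octan-2-yl]methyl methyl malonate | COC(=O)CC(=O)OC[C@@]1(COCc2ccccc2)C(=O)C[C@@H]3OC[C@H]1C3(C)C | intermediate
10 | [2-(hydroxymethyl)-8,8-dimethyl-3-oxo-6-oxabicyclo[3.2.1]octan-2-yl]methyl methyl malonate | COC(=O)CC(=O)OC[C@@]1(CO)C(=O)C[C@@H]2OC[C@H]1C2(C)C | intermediate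
11 | [2-formyl-8,8-dimethyl-3-oxo-6-oxabicyclo[3.2.1]octan-2-yl]methyl methyl malonate (not isolated) | COC(=O)CC(=O)OC[C@@]1(C=O)C(=O)C[C@@H]2OC[C@H]1C2(C)C | intermediate
12 | spiro 3-methoxycarbonyl-5,6-dihydropyran-2-one on the 8,8-dimethyl-6-oxabicyclo[3.2.1]octan-3-one | COC(=O)C1=C[C@]2(COC1=O)C(=O)C[C@@H]3OC[C@H]2C3(C)C | intermediate
13 | C9-vinyl spiro lactone with C8 methyl ester (C8 labile, drawn with ester trans to vinyl) | C=C[C@@H]1[C@@H](C(=O)OC)C(=O)OC[C@]13C(=O)C[C@@H]4OC[C@H]3C4(C)C | intermediate
14 | methyl acrylate | C=CC(=O)OC | starting material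
15 | (tert-butyldimethylsilyloxy)acetaldehyde | O=CCO[Si](C)(C)C(C)(C)C | starting material
16 | methyl 4-(tert-butyldimethylsilyloxy)-3-hydroxy-2-methylenebutanoate (racemic) | C=C(C(=O)OC)C(O)CO[Si](C)(C)C(C)(C)C | intermediate
17 | methyl 3-acetoxy-4-(tert-butyldimethylsilyloxy)-2-methylenebutanoate (racemic) | C=C(C(=O)OC)C(OC(C)=O)CO[Si](C)(C)C(C)(C)C | intermediate
18 | sodium benzenesulfinate | [Na+].[O-]S(=O)c1ccccc1 | starting material
19 | methyl (Z)-4-(tert-butyldimethylsilyloxy)-2-(phenylsulfonylmethyl)but-2-enoate | CC(C)(C)[Si](C)(C)OC/C=C(\CS(=O)(=O)c1ccccc1)C(=O)OC | intermediate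
20 | methyl (Z)-4-bromo-2-(phenylsulfonylmethyl)but-2-enoate | BrC/C=C(\CS(=O)(=O)c1ccccc1)C(=O)OC | intermediate
21 | key-step precursor: spiro lactone with C9 vinyl, C8 methyl ester and C8 allyl sulfone chain | C=C[C@@H]1[C@](C/C=C(\CS(=O)(=O)c2ccccc2)C(=O)OC)(C(=O)OC)C(=O)OC[C@]13C(=O)C[C@@H]4OC[C@H]3C4(C)C | intermediate
22 | B-alkylcatecholborane, boron on C12 (not isolated) | B1(Oc2ccccc2O1)CC[C@@H]3[C@](C/C=C(\CS(=O)(=O)c4ccccc4)C(=O)OC)(C(=O)OC)C(=O)OC[C@]35C(=O)C[C@@H]6OC[C@H]5C6(C)C | intermediate
23 | key-step product: ring-A acrylate with the C8 methyl ester, trans-fused lactone | C=C(C(=O)OC)[C@@H]1CC[C@@H]2[C@](C1)(C(=O)OC)C(=O)OC[C@]23C(=O)C[C@@H]4OC[C@H]3C4(C)C | intermediate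
24 | methyl ester of the target, cis-fused lactone | C=C(C(=O)OC)[C@@H]1CC[C@@H]2[C@H](C1)C(=O)OC[C@]21C(=O)C[C@@H]2OC[C@H]1C2(C)C | intermediate
25 | CNP0268721.1 | C=C(C(=O)O)[C@@H]1CC[C@@H]2[C@H](C1)C(=O)OC[C@]21C(=O)C[C@@H]2OC[C@H]1C2(C)C | target

Total step count: 17. Longest linear sequence: 13 (steps 1–9 and 14–17).

Steps most likely to fail

Step 15.
- What may go wrong: the 6-exo closure may be too slow. The C12 radical may then be lost to hydrogen abstraction from the medium or to 1,5-hydrogen transfer from allylic C14. A primary radical may also be released from boron too sluggishly to keep the chain going, and the ketone may be partly reduced during hydroboration.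
- Fallback: the radical is made by iodine abstraction instead of homolytic substitution at boron.
- Setting out from 21, the same RhCl(PPh3)3-catalysed hydroboration is worked up with NaBO3·4H2O to the primary C12 alcohol F1.
- I2/PPh3/imidazole turns this into the primary C12 iodide F2.
- Irradiation of F2 with (Bu3Sn)2 in benzene runs the known ditin-mediated allyl sulfone chain. Bu3Sn• takes iodine, the C12 radical closes on C13, and the expelled PhSO2• regenerates Bu3Sn• from the ditin.
- The route is rejoined at 23.

Step 3.
- What may go wrong: deprotonation of the hindered tertiary C10–H may be slow, the lithium enolate may lose benzyl oxide by β-elimination, and the aldolate may revert by retro-aldol cleavage.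
- Fallback: the basic enolate is replaced by a neutral silyl nucleophile.
- Setting out from 3, TMSOTf/Et3N in CH2Cl2 gives the tetrasubstituted trimethylsilyl dienol ether F3.
- F3 undergoes a Mukaiyama-type hydroxymethylation with aqueous formaldehyde and Sc(OTf)3 (cat.) in THF/H2O, again from the face opposite the vinyl group.
- The route is rejoined at 4.

Step 1.
- What may go wrong: conversion at the neopentyl β-carbon may be low, the vinyl reagent may protodeboronate, a second addition may occur, and enantioselectivity may erode.
- Fallback: the absolute configuration is relayed through a removable sulfide.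
- Setting out from 1, an organocatalytic asymmetric sulfa-Michael addition of naphthalene-2-thiol is run with (DHQD)2PYR or its pseudo-enantiomer, whichever places sulfur as drawn. This gives 4,4-dimethyl-5-(naphthalen-2-ylsulfanyl)cyclohex-2-en-1-one F4.
- CH2=CHMgBr/CuBr·SMe2/TMSCl then adds to the remaining enone trans to the sulfide, giving trans-4,4-dimethyl-3-(naphthalen-2-ylsulfanyl)-5-vinylcyclohexan-1-one F5.
- mCPBA at −78 °C gives the sulfoxide F6, which loses the sulfenic acid on warming with Et3N.
- The route is rejoined at 2.

Further compounds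
F1 | step 15 | primary C12 alcohol from 21 | OCC[C@@H]1[C@](C/C=C(\CS(=O)(=O)c2ccccc2)C(=O)OC)(C(=O)OC)C(=O)OC[C@]13C(=O)C[C@@H]4OC[C@H]3C4(C)C
F2 | step 15 | primary C12 iodide | ICC[C@@H]1[C@](C/C=C(\CS(=O)(=O)c2ccccc2)C(=O)OC)(C(=O)OC)C(=O)OC[C@]13C(=O)C[C@@H]4OC[C@H]3C4(C)C
F3 | step 3 | trimethylsilyl dienol ether of 3 | C=C[C@@H]1C(COCc2ccccc2)=C(O[Si](C)(C)C)C=CC1(C)C
F4 | step 1 | 4,4-dimethyl-5-(naphthalen-2-ylsulfanyl)cyclohex-2-en-1-one | O=C1C=CC(C)(C)[C@H](Sc2ccc3ccccc3c2)C1
F5 | step 1 | trans-4,4-dimethyl-3-(naphthalen-2-ylsulfanyl)-5-vinylcyclohexan-1-one | C=C[C@@H]1CC(=O)C[C@@H](Sc2ccc3ccccc3c2)C1(C)C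
F6 | step 1 | sulfoxide of F5 (mixture at sulfur) | C=C[C@@H]1CC(=O)C[C@@H](S(=O)c2ccc3ccccc3c2)C1(C)C
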